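**Retrosynthetic overview**
1. Furofuran ring E (C1–C2–O3–C4–C5) is disconnected first, at O3–C2. It comes from the para-quinone methide of ring A, that is, from a lariciresinol-type 4-benzyltetrahydrofuran in which C2 is still a CH2 group.
2. The key disconnection cuts the ring A C1–C2 bond together with the C5–C1 bond of ring F. This leads back to a para-bromophenol carrying the complete keto side chain and to an acyclic epoxy allyl ether. A single titanocene/nickel relay opens the epoxide, closes ring F by 5-exo radical attack and arylates the new primary radical.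
3. Enabling feature: ring F (C5–C6–O7–C8–C1) with its exocyclic carbon C2 is the footprint of a 3-oxa-5-hexenyl radical closure, and C5 carries the C4H2–O3 arm that an opened terminal epoxide leaves. C2 lies para to the free OH of ring A, whose two ortho positions are blocked, so C2 can enter as CH2 and be raised to the ether level afterwards.
4. Ring G (the 2,3-cis dihydrobenzofuran) comes from a dirhodium carbene C–H insertion, C6 from a Sharpless kinetic resolution, and the side-chain centre from an Evans syn aldol followed by oxidation. Rings C and D both come from vanillin.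
5. Order of ring formation: G (step 6), F (step 21), E (step 22).

Key step: step 21

**Locants and letters.** The furofuran is numbered as 3,7-dioxabicyclo[3.3.0]octane: C1, C2 (bears ring A), O3, C4, C5, C6 (bears ring B), O7, C8.
- Ring E is C1–C2–O3–C4–C5 and ring F is C5–C6–O7–C8–C1.
- Ring A is the phenol ring on C2; its C1 is the carbon para to the OH.
- Ring B is the benzo ring of the dihydrobenzofuran.
- Ring C is the aroyl ring.
- Ring D is the aryl ring on dihydrobenzofuran C-2.
- Ring G is the oxygen ring of the dihydrobenzofuran.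
- TIPS = triisopropylsilyl and TBS = tert-butyldimethylsilyl.
- DBF = the (2S,3S)-3-(TBS-oxymethyl)-7-methoxy-2-[3-methoxy-4-(TIPS-oxy)phenyl]-2,3-dihydrobenzofuran-5-yl group (2,3-cis).

**Reading of the target.** The furofuran is (1R,2S,5R,6S) with both aryl groups exo (the pinoresinol array). The dihydrobenzofuran is (2S,3S), which is 2,3-cis. The side-chain carbon is S.

**Assumption.** Rh2(R-PTTL)4 is taken to give the (2S,3R)-cis ester in step 6. If the sense of induction on this substrate is the opposite one, Rh2(S-PTTL)4 is used instead.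

Step 1
Reactants: 1 vanillin
Product: 2 3-methoxy-4-(TIPS-oxy)benzaldehyde
Conditions: TIPSCl, imidazole, DMF, rt
Reagents that add atoms: triisopropylsilyl chloride CC(C)[Si](Cl)(C(C)C)C(C)C
Why: Routine imidazole-promoted silylation of a phenol; the bulky TIPS ether is chosen because it has to outlast hydride, organolithium, alkoxide and low-valent metal steps and still leave with fluoride at the end.

Step 2
Reactants: 2 3-methoxy-4-(TIPS-oxy)benzaldehyde
Product: 3 [3-methoxy-4-(TIPS-oxy)phenyl]methanol
Conditions: NaBH4, MeOH, 0 °C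
Reagents that add atoms: none
Why: Borohydride reduction of an aryl aldehyde, to which the silyl ether is inert.

Step 3
Reactants: 4 4-bromo-2-methoxyphenol
Product: 5 4-bromo-2-iodo-6-methoxyphenol
Conditions: NIS, TsOH (cat.), MeCN, rt
Reagents that add atoms: N-iodosuccinimide O=C1CCC(=O)N1I
Why: Electrophilic aromatic iodination directed by the free OH, whose para position is blocked by bromine and one ortho position by OMe, so iodine should enter the remaining ortho carbon.

Step 4
Reactants: 5 4-bromo-2-iodo-6-methoxyphenol; 3 [3-methoxy-4-(TIPS-oxy)phenyl]methanol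
Product: 6 5-bromo-1-iodo-3-methoxy-2-{[3-methoxy-4-(TIPS-oxy)benzyl]oxy}benzene
Conditions: PPh3, DIAD, THF, 0 °C to rt
Reagents that add atoms: none
Why: Mitsunobu etherification of an acidic, doubly flanked phenol with a primary benzylic alcohol, which avoids the unstable para-silyloxybenzyl halide; no stereocentre is involved.

Step 5
Reactants: 6 5-bromo-1-iodo-3-methoxy-2-{[3-methoxy-4-(TIPS-oxy)benzyl]oxy}benzene
Product: 7 ethyl 2-(5-bromo-3-methoxy-2-{[3-methoxy-4-(TIPS-oxy)benzyl]oxy}phenyl)-2-diazoacetate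
Conditions: ethyl diazoacetate, Pd(PPh3)4 (5 mol%), Ag2CO3 (0.5 equiv), Et3N, toluene, rt
Reagents that add atoms: ethyl diazoacetate CCOC(=O)C=[N+]=[N-]
Why: Palladium-catalysed cross-coupling of an aryl iodide with the C–H bond of ethyl diazoacetate, a known direct entry to aryl diazoacetates; at room temperature oxidative addition should pick the carbon–iodine bond over the carbon–bromine bond, and the diazo group is retained.

Step 6
Reactants: 7 ethyl 2-(5-bromo-3-methoxy-2-{[3-methoxy-4-(TIPS-oxy)benzyl]oxy}phenyl)-2-diazoacetate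
Product: 8 ethyl (2S,3R)-5-bromo-7-methoxy-2-[3-methoxy-4-(TIPS-oxy)phenyl]-2,3-dihydrobenzofuran-3-carboxylate (2,3-cis)
Conditions: Rh2(R-PTTL)4 (dirhodium tetrakis[N-phthaloyl-(R)-tert-leucinate], 1 mol%), toluene, −60 °C
Reagents that add atoms: none
Why: Intramolecular 1,5 C–H insertion of a donor/acceptor dirhodium carbene into the electron-rich benzylic ether CH2, a reaction type known to give 2-aryl-2,3-dihydrobenzofuran-3-carboxylates as the cis isomers; C-2 and C-3 of ring G are both set in the concerted insertion by the chiral carboxylate ligands.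

Step 7
Reactants: 8 ethyl (2S,3R)-5-bromo-7-methoxy-2-[3-methoxy-4-(TIPS-oxy)phenyl]-2,3-dihydrobenzofuran-3-carboxylate
Product: 9 {(2S,3S)-5-bromo-7-methoxy-2-[3-methoxy-4-(TIPS-oxy)phenyl]-2,3-dihydrobenzofuran-3-yl}methanol (2,3-cis)
Conditions: DIBAL-H (iBu2AlH, 2.5 equiv), CH2Cl2, −78 to 0 °C; aq. Rochelle salt
Reagents that add atoms: none
Why: DIBAL-H reduction of the ester to the primary alcohol; the reagent is non-basic, so the kinetically formed cis ester should not epimerise at C-3 before the carbonyl group is gone, and afterwards that centre is no longer acidic.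

Step 8
Reactants: 9 {(2S,3S)-5-bromo-7-methoxy-2-[3-methoxy-4-(TIPS-oxy)phenyl]-2,3-dihydrobenzofuran-3-yl}methanol
Product: 10 DBF bromide, (2S,3S)-5-bromo-3-(TBS-oxymethyl)-7-methoxy-2-[3-methoxy-4-(TIPS-oxy)phenyl]-2,3-dihydrobenzofuran
Conditions: TBSCl, imidazole, CH2Cl2, rt
Reagents that add atoms: tert-butyldimethylsilyl chloride CC(C)(C)[Si](C)(C)Cl
Why: Standard silylation of a primary alcohol, so that no acidic hydrogen is left for the organolithium step.

Step 9
Reactants: 10 DBF bromide
Product: 12 1-(DBF)prop-2-en-1-ol (both carbinol epimers), via aryllithium 11 (not isolated)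
Conditions: n-BuLi, THF, −78 °C; acrolein, −78 °C; then H2O
Reagents that add atoms: n-butyllithium [Li]CCCC (lithium, to 11 only); acrolein C=CC=O
Why: Bromine–lithium exchange and 1,2-addition of the aryllithium to acrolein; the new carbinol centre (the future C6) is not controlled here and is sorted out in step 10.

Step 10
Reactants: 12 1-(DBF)prop-2-en-1-ol (both carbinol epimers)
Product: 13 (R)-(DBF)[(2S)-oxiran-2-yl]methanol (erythro epoxy alcohol)
Conditions: Ti(OiPr)4 (0.2 equiv), D-(−)-diisopropyl tartrate (0.24 equiv), t-BuOOH (0.55 equiv), 4 Å MS, CH2Cl2, −20 °C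
Reagents that add atoms: tert-butyl hydroperoxide CC(C)(C)OO
Why: Sharpless kinetic resolution: with D-(−)-DIPT the (S)-carbinol epimer is the fast-reacting one and gives the erythro epoxy alcohol, so reagent control fixes C6 while the (R)-epimer stays behind as unchanged allylic alcohol; the configuration of the epoxide carbon has no consequence later.

Step 11
Reactants: 13 (R)-(DBF)[(2S)-oxiran-2-yl]methanol
Product: 14 (2S)-2-[(R)-(allyloxy)(DBF)methyl]oxirane
Conditions: NaH, allyl bromide, Bu4NI (cat.), THF, 0 °C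
Reagents that add atoms: allyl bromide C=CCBr
Why: Williamson etherification of the sodium alkoxide; the aprotic solvent and low temperature should hold back Payne migration, and the TIPS and TBS ethers tolerate the short exposure.

Step 12
Reactants: 15 2-allyl-6-methoxyphenol (o-eugenol)
Product: 16 1-allyl-2-(benzyloxy)-3-methoxybenzene
Conditions: BnBr, K2CO3, DMF, rt
Reagents that add atoms: benzyl bromide BrCc1ccccc1
Why: Williamson etherification; benzyl is chosen because it can later be removed under strictly neutral conditions next to a sensitive ketone.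

Step 13
Reactants: 16 1-allyl-2-(benzyloxy)-3-methoxybenzene
Product: 18 2-[2-(benzyloxy)-3-methoxyphenyl]acetic acid, via arylacetaldehyde 17 (not isolated)
Conditions: OsO4 (1 mol%), Oxone (4 equiv), DMF, rt
Reagents that add atoms: potassium peroxymonosulfate (active part of Oxone) [K+].OOS([O-])(=O)=O
Why: Osmium-catalysed oxidative cleavage of a terminal alkene with Oxone (dihydroxylation, glycol cleavage and aldehyde oxidation in one flask), which turns the allyl group into the acetic acid chain without touching the benzyl ether.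

Step 14
Reactants: 18 2-[2-(benzyloxy)-3-methoxyphenyl]acetic acid
Product: 20 (R)-4-benzyl-3-{2-[2-(benzyloxy)-3-methoxyphenyl]acetyl}oxazolidin-2-one, via mixed pivalic anhydride 19 (not isolated)
Conditions: PivCl, Et3N, THF, 0 °C; then LiCl, (R)-4-benzyl-2-oxazolidinone, rt
Reagents that add atoms: pivaloyl chloride CC(C)(C)C(=O)Cl (to 19 only); (R)-4-benzyl-2-oxazolidinone O=C1N[C@H](Cc2ccccc2)CO1
Why: N-Acylation of the Evans auxiliary through the mixed pivalic anhydride, with attack at the less hindered arylacetyl carbonyl group.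

Step 15
Reactants: 20 (R)-4-benzyl-3-{2-[2-(benzyloxy)-3-methoxyphenyl]acetyl}oxazolidin-2-one; 2 3-methoxy-4-(TIPS-oxy)benzaldehyde
Product: 22 (R)-4-benzyl-3-{(2R,3R)-2-[2-(benzyloxy)-3-methoxyphenyl]-3-hydroxy-3-[3-methoxy-4-(TIPS-oxy)phenyl]propanoyl}oxazolidin-2-one (syn), via Z-boron enolate 21 (not isolated)
Conditions: Bu2BOTf, Et3N, CH2Cl2, −78 to 0 °C; 2, −78 to 0 °C; MeOH, pH 7 buffer, H2O2
Reagents that add atoms: dibutylboron triflate CCCCB(CCCC)OS(=O)(=O)C(F)(F)F (boron unit, to 21 only)
Why: Evans syn aldol reaction: the Z-boron enolate reacts through a Zimmerman–Traxler chair on the face away from the benzyl group of the (R)-auxiliary, which sets the aryl-bearing carbon (2R here, the S centre of the final keto side chain) and the carbinol carbon (3R).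

Step 16
Reactants: 22 syn aldol imide
Product: 23 (1R,2S)-2-[2-(benzyloxy)-3-methoxyphenyl]-1-[3-methoxy-4-(TIPS-oxy)phenyl]propane-1,3-diol
Conditions: LiBH4, MeOH (1 equiv), Et2O/THF, 0 °C
Reagents that add atoms: none
Why: Reductive removal of the oxazolidinone with LiBH4, run cold to hold back retro-aldol cleavage; neither stereocentre is touched.

Step 17
Reactants: 23 (1R,2S)-diol
Product: 24 (1R,2S)-2-[2-(benzyloxy)-3-methoxyphenyl]-3-(TBS-oxy)-1-[3-methoxy-4-(TIPS-oxy)phenyl]propan-1-ol
Conditions: TBSCl (1.05 equiv), imidazole, CH2Cl2, 0 °C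
Reagents that add atoms: tert-butyldimethylsilyl chloride CC(C)(C)[Si](C)(C)Cl
Why: Rate-selective silylation of the primary hydroxyl group over the hindered secondary benzylic one.

Step 18
Reactants: 24 mono-TBS ether
Product: 25 (S)-2-[2-(benzyloxy)-3-methoxyphenyl]-3-(TBS-oxy)-1-[3-methoxy-4-(TIPS-oxy)phenyl]propan-1-one
Conditions: Dess–Martin periodinane, CH2Cl2, 0 °C
Reagents that add atoms: none
Why: Dess–Martin oxidation of the benzylic alcohol under nearly neutral, base-free conditions, so the new alpha-aryl ketone should neither enolise nor lose the beta-silyloxy group.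

Step 19
Reactants: 25 benzyl-protected ketone
Product: 26 (S)-3-(TBS-oxy)-2-(2-hydroxy-3-methoxyphenyl)-1-[3-methoxy-4-(TIPS-oxy)phenyl]propan-1-one
Conditions: H2 (1 atm), Pd/C, EtOAc, rt
Reagents that add atoms: none
Why: Neutral hydrogenolysis of the aryl benzyl ether, placed before the bromination so that no carbon–bromine bond is at risk; the electron-rich aroyl ketone and the silyl ethers should be untouched at one atmosphere.

Step 20
Reactants: 26 ring A phenol
Product: 27 (S)-2-(5-bromo-2-hydroxy-3-methoxyphenyl)-3-(TBS-oxy)-1-[3-methoxy-4-(TIPS-oxy)phenyl]propan-1-one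
Conditions: NBS (1.0 equiv), CH2Cl2, −20 °C
Reagents that add atoms: N-bromosuccinimide O=C1CCC(=O)N1Br
Why: Electrophilic aromatic bromination: ring A alone carries a free OH and both of its ortho positions are occupied, while ring C is deactivated by the acyl group, so bromine should enter para to the OH, at ring A C1.

Step 21
Reactants: 14 (2S)-2-[(R)-(allyloxy)(DBF)methyl]oxirane; 27 ring A bromophenol ketone
Product: 28 (S)-3-(TBS-oxy)-2-[2-hydroxy-5-{[(3R,4R,5S)-5-(DBF)-4-(hydroxymethyl)tetrahydrofuran-3-yl]methyl}-3-methoxyphenyl]-1-[3-methoxy-4-(TIPS-oxy)phenyl]propan-1-one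
Conditions: NiCl2(dme) (10 mol%), 4,4'-di-tert-butyl-2,2'-bipyridine (12 mol%), Cp2TiCl2 (20 mol%), Mn powder (3 equiv), 2,4,6-collidine hydrochloride (1.5 equiv), THF/DMPU, rt, slow addition of 14
Reagents that add atoms: none
Why: Proposed new method: Cp2TiCl (trivalent titanium, made from Cp2TiCl2 and Mn) opens the terminal epoxide of 14 homolytically to the secondary C5 radical bearing the C4H2–O–Ti arm, this 3-oxa-5-hexenyl radical closes onto the allyl ether before it meets nickel, and the resulting primary C2 radical is captured by the aryl nickel bromide formed from zerovalent nickel and 27, after which reductive elimination from trivalent nickel makes the ring A C1–C2 bond while collidinium chloride releases the C4 alcohol and Mn returns both metals. The closest known reaction types are the titanocene/nickel co-catalysed cross-electrophile coupling of epoxides with aryl bromides (without cyclisation), the nickel-catalysed reductive cyclisation–arylation of alkenyl halides, and the stoichiometric Cp2TiCl cyclisation of just such aryl epoxy allyl ethers to 2-aryl-3-hydroxymethyl-4-alkyl tetrahydrofurans, so only the merger is new. The one ring closed, ring F, forms by 5-exo-trig attack of the C5 radical on the internal alkene carbon C1. C5 is planar at the radical stage, so the epoxide configuration is erased and both new centres are set by C6 alone through a chair-like Beckwith–Houk transition state with ring B pseudo-equatorial, which places the C5 CH2O arm trans to ring B and the C1 CH2 group cis to that arm. The step needs ring closure before capture (secured by the oxygen in the tether and the low nickel loading), opening of the epoxide toward the more substituted radical (secured by titanium, and by bromide rather than iodide as the halide so that little halohydrin forms), and survival of the ketone, its alpha stereocentre and the free phenol (secured by the collidine/collidinium buffer at room temperature and by the electron-rich, hindered aroyl group, which resists ketyl formation).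

Step 22
Reactants: 28 lariciresinol-type tetrahydrofuran
Product: 30 tetrasilyl ether of the target with (1R,2S,5R,6S)-furofuran and free OH on ring A, via para-quinone methide 29 (not isolated)
Conditions: DDQ (1.05 equiv), CH2Cl2, 0 °C
Reagents that add atoms: none
Why: DDQ dehydrogenates the only free 4-alkylphenol (ring A) to the para-quinone methide, a known oxidation type, and the C4 hydroxyl group that step 21 placed cis to C2 adds to it in a 5-exo-trig 1,6-addition that restores ring A and closes ring E; ring A should end on the convex face of the cis-fused bicycle (C2 S) because that closure avoids the concave face and remains reversible through 29.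

Step 23
Reactants: 30 tetrasilyl ether of the target
Product: 31 target CNP0174045.1
Conditions: Et3N·3HF, THF, rt
Reagents that add atoms: none
Why: Fluoride-driven cleavage of all four silyl ethers with mildly acidic Et3N·3HF, chosen because base would endanger the alpha-aryl beta-hydroxy ketone (epimerisation, retro-aldol) and the cis ring G (opening through a quinone methide), while strong acid would dehydrate the ortho-hydroxyaryl ketone to a benzofuran.

**Compound list**
1 | vanillin | COc1cc(C=O)ccc1O | starting material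
2 | 3-methoxy-4-(TIPS-oxy)benzaldehyde | COc1cc(C=O)ccc1O[Si](C(C)C)(C(C)C)C(C)C | intermediate
3 | [3-methoxy-4-(TIPS-oxy)phenyl]methanol | COc1cc(CO)ccc1O[Si](C(C)C)(C(C)C)C(C)C | intermediate
4 | 4-bromo-2-methoxyphenol | COc1cc(Br)ccc1O | starting material
5 | 4-bromo-2-iodo-6-methoxyphenol | COc1cc(Br)cc(I)c1O | intermediate
6 | 5-bromo-1-iodo-3-methoxy-2-{[3-methoxy-4-(TIPS-oxy)benzyl]oxy}benzene | COc1cc(Br)cc(I)c1OCc1ccc(O[Si](C(C)C)(C(C)C)C(C)C)c(OC)c1 | intermediate
7 | ethyl 2-aryl-2-diazoacetate | CCOC(=O)C(=[N+]=[N-])c1cc(Br)cc(OC)c1OCc1ccc(O[Si](C(C)C)(C(C)C)C(C)C)c(OC)c1 | intermediate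
8 | ethyl (2S,3R)-cis-dihydrobenzofuran-3-carboxylate | Brc1cc(OC)c2c(c1)[C@@H](C(=O)OCC)[C@@H](c1ccc(O[Si](C(C)C)(C(C)C)C(C)C)c(OC)c1)O2 | intermediate
9 | (2S,3S)-cis-dihydrobenzofuran-3-ylmethanol | Brc1cc(OC)c2c(c1)[C@@H](CO)[C@@H](c1ccc(O[Si](C(C)C)(C(C)C)C(C)C)c(OC)c1)O2 | intermediate
10 | DBF bromide | Brc1cc(OC)c2c(c1)[C@@H](CO[Si](C)(C)C(C)(C)C)[C@@H](c1ccc(O[Si](C(C)C)(C(C)C)C(C)C)c(OC)c1)O2 | intermediate
11 | DBF lithium (aryllithium) | [Li]c1cc(OC)c2c(c1)[C@@H](CO[Si](C)(C)C(C)(C)C)[C@@H](c1ccc(O[Si](C(C)C)(C(C)C)C(C)C)c(OC)c1)O2 | intermediate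
12 | 1-(DBF)prop-2-en-1-ol, both carbinol epimers | C=CC(O)c1cc(OC)c2c(c1)[C@@H](CO[Si](C)(C)C(C)(C)C)[C@@H](c1ccc(O[Si](C(C)C)(C(C)C)C(C)C)c(OC)c1)O2 | intermediate
13 | (R)-(DBF)[(2S)-oxiran-2-yl]methanol | O[C@@H]([C@@H]1CO1)c1cc(OC)c2c(c1)[C@@H](CO[Si](C)(C)C(C)(C)C)[C@@H](c1ccc(O[Si](C(C)C)(C(C)C)C(C)C)c(OC)c1)O2 | intermediate
14 | (2S)-2-[(R)-(allyloxy)(DBF)methyl]oxirane | C=CCO[C@@H]([C@@H]1CO1)c1cc(OC)c2c(c1)[C@@H](CO[Si](C)(C)C(C)(C)C)[C@@H](c1ccc(O[Si](C(C)C)(C(C)C)C(C)C)c(OC)c1)O2 | intermediate
15 | 2-allyl-6-methoxyphenol | C=CCc1cccc(OC)c1O | starting material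
16 | 1-allyl-2-(benzyloxy)-3-methoxybenzene | C=CCc1cccc(OC)c1OCc1ccccc1 | intermediate
17 | 2-[2-(benzyloxy)-3-methoxyphenyl]acetaldehyde | O=CCc1cccc(OC)c1OCc1ccccc1 | intermediate
18 | 2-[2-(benzyloxy)-3-methoxyphenyl]acetic acid | OC(=O)Cc1cccc(OC)c1OCc1ccccc1 | intermediate
19 | arylacetic pivalic anhydride | CC(C)(C)C(=O)OC(=O)Cc1cccc(OC)c1OCc1ccccc1 | intermediate
20 | (R)-N-arylacetyl-4-benzyloxazolidin-2-one | O=C(Cc1cccc(OC)c1OCc1ccccc1)N1[C@H](Cc2ccccc2)COC1=O | intermediate
21 | Z-dibutylboron enolate of 20 | CCCCB(CCCC)O/C(=C\c1cccc(OC)c1OCc1ccccc1)N1[C@H](Cc2ccccc2)COC1=O | intermediate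
22 | (2R,3R)-syn aldol imide | COc1cc([C@H](O)[C@H](C(=O)N2[C@H](Cc3ccccc3)COC2=O)c2cccc(OC)c2OCc2ccccc2)ccc1O[Si](C(C)C)(C(C)C)C(C)C | intermediate
23 | (1R,2S)-1,3-diol | COc1cc([C@H](O)[C@H](CO)c2cccc(OC)c2OCc2ccccc2)ccc1O[Si](C(C)C)(C(C)C)C(C)C | intermediate
24 | (1R,2S)-mono-TBS ether | COc1cc([C@H](O)[C@H](CO[Si](C)(C)C(C)(C)C)c2cccc(OC)c2OCc2ccccc2)ccc1O[Si](C(C)C)(C(C)C)C(C)C | intermediate
25 | (S)-ketone, ring A O-benzyl | COc1cc(C(=O)[C@H](CO[Si](C)(C)C(C)(C)C)c2cccc(OC)c2OCc2ccccc2)ccc1O[Si](C(C)C)(C(C)C)C(C)C | intermediate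
26 | (S)-ketone, ring A phenol | COc1cc(C(=O)[C@H](CO[Si](C)(C)C(C)(C)C)c2cccc(OC)c2O)ccc1O[Si](C(C)C)(C(C)C)C(C)C | intermediate
27 | (S)-ketone, ring A para-bromophenol | COc1cc(C(=O)[C@H](CO[Si](C)(C)C(C)(C)C)c2cc(Br)cc(OC)c2O)ccc1O[Si](C(C)C)(C(C)C)C(C)C | intermediate
28 | lariciresinol-type coupled tetrahydrofuran | COc1cc(C(=O)[C@H](CO[Si](C)(C)C(C)(C)C)c2cc(C[C@H]3CO[C@H](c4cc(OC)c5c(c4)[C@@H](CO[Si](C)(C)C(C)(C)C)[C@@H](c4ccc(O[Si](C(C)C)(C(C)C)C(C)C)c(OC)c4)O5)[C@H]3CO)cc(OC)c2O)ccc1O[Si](C(C)C)(C(C)C)C(C)C | intermediate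
29 | para-quinone methide of ring A | COc1cc(C(=O)[C@H](CO[Si](C)(C)C(C)(C)C)C2=CC(=C[C@H]3CO[C@H](c4cc(OC)c5c(c4)[C@@H](CO[Si](C)(C)C(C)(C)C)[C@@H](c4ccc(O[Si](C(C)C)(C(C)C)C(C)C)c(OC)c4)O5)[C@H]3CO)C=C(OC)C2=O)ccc1O[Si](C(C)C)(C(C)C)C(C)C | intermediate
30 | tetrasilyl ether of the target | COc1cc(C(=O)[C@H](CO[Si](C)(C)C(C)(C)C)c2cc([C@H]3OC[C@H]4[C@@H]3CO[C@@H]4c3cc(OC)c4c(c3)[C@@H](CO[Si](C)(C)C(C)(C)C)[C@@H](c3ccc(O[Si](C(C)C)(C(C)C)C(C)C)c(OC)c3)O4)cc(OC)c2O)ccc1O[Si](C(C)C)(C(C)C)C(C)C | intermediate
31 | CNP0174045.1 | COc1cc(C(=O)[C@H](CO)c2cc([C@H]3OC[C@H]4[C@@H]3CO[C@@H]4c3cc(OC)c4c(c3)[C@@H](CO)[C@@H](c3ccc(O)c(OC)c3)O4)cc(OC)c2O)ccc1O | target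

**Step count.** The route has 23 steps in total. The longest linear sequence is 13 steps, from vanillin through steps 1, 2, 4 to 11 and 21 to 23.

**Steps most likely to fail**

1. **Step 21.** Several processes could compete with the relay:
   - capture of the secondary C5 radical by nickel, or its reduction by titanium, before ring closure;
   - reduction of the cyclised radical instead of its arylation;
   - homocoupling of the aryl bromide;
   - ketyl formation at the aroyl group.

   The fallback separates the events into known chemistry. It sets out from 14 and comes back at 28. Stoichiometric Cp2TiCl (from Cp2TiCl2 and Zn dust, THF, rt) carries out the established reductive epoxide opening and 5-exo cyclisation. The alkyl titanium species formed from the cyclised radical and a second Cp2TiCl is quenched cold with I2 to give [(2S,3R,4R)-2-(DBF)-4-(iodomethyl)tetrahydrofuran-3-yl]methanol F1. This iodide is then joined to 27 by the known nickel-catalysed cross-electrophile coupling of a primary alkyl iodide with an aryl bromide (NiI2, 4,4'-di-tert-butyl-2,2'-bipyridine, Mn, DMPU, rt), which gives 28.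

2. **Step 22.** Three things could go wrong:
   - loss of the hydrogen at the side-chain carbon ortho to the phenol instead of a C2 hydrogen (ortho- rather than para-quinone methide formation, which would erase the side-chain stereocentre);
   - hydride abstraction at C6 or at dihydrobenzofuran C-2;
   - closure onto the concave face.

   The fallback closes ring E by hydrogen atom transfer to an alkoxy radical instead of by phenol oxidation. It sets out from 27 and 14 and comes back at 31. Compound 27 is silylated (TBSCl, imidazole, DMF) to (S)-2-[5-bromo-2-(TBS-oxy)-3-methoxyphenyl]-3-(TBS-oxy)-1-[3-methoxy-4-(TIPS-oxy)phenyl]propan-1-one F2. This is coupled with 14 under the conditions of step 21 to give the ring A TBS ether of 28 F3. A Suárez hypoiodite reaction (PhI(OAc)2, I2, CH2Cl2/cyclohexane, visible light) turns the C4 alcohol into its alkoxy radical. That radical abstracts a benzylic C2 hydrogen through a six-membered transition state and closes the tetrahydrofuran, giving the pentasilyl ether of the target F4. The conditions of step 23 then deliver 31.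

3. **Step 6.** The insertion could show insufficient cis selectivity or enantioselectivity at this doubly flanked ether, or the carbene could dimerise. The fallback builds ring G from the aldol series by C–O bond formation. It sets out from 24 and comes back at 10. Hydrogenolysis (H2, Pd/C, EtOAc) gives (1R,2S)-3-(TBS-oxy)-2-(2-hydroxy-3-methoxyphenyl)-1-[3-methoxy-4-(TIPS-oxy)phenyl]propan-1-ol F5. Para-bromination with NBS gives its 5-bromo derivative F6. A Mitsunobu cycloetherification (PPh3, DIAD, THF, −20 °C) then closes the ring with inversion at the benzylic carbinol, which converts the syn (1R,2S) array into the 2,3-cis dihydrobenzofuran 10.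

**Further compounds**
F1 | step 21 | [(2S,3R,4R)-2-(DBF)-4-(iodomethyl)tetrahydrofuran-3-yl]methanol | IC[C@H]1CO[C@H](c2cc(OC)c3c(c2)[C@@H](CO[Si](C)(C)C(C)(C)C)[C@@H](c2ccc(O[Si](C(C)C)(C(C)C)C(C)C)c(OC)c2)O3)[C@H]1CO
F2 | step 22 | (S)-2-[5-bromo-2-(TBS-oxy)-3-methoxyphenyl]-3-(TBS-oxy)-1-[3-methoxy-4-(TIPS-oxy)phenyl]propan-1-one | COc1cc(C(=O)[C@H](CO[Si](C)(C)C(C)(C)C)c2cc(Br)cc(OC)c2O[Si](C)(C)C(C)(C)C)ccc1O[Si](C(C)C)(C(C)C)C(C)C
F3 | step 22 | ring A TBS ether of 28 | COc1cc(C(=O)[C@H](CO[Si](C)(C)C(C)(C)C)c2cc(C[C@H]3CO[C@H](c4cc(OC)c5c(c4)[C@@H](CO[Si](C)(C)C(C)(C)C)[C@@H](c4ccc(O[Si](C(C)C)(C(C)C)C(C)C)c(OC)c4)O5)[C@H]3CO)cc(OC)c2O[Si](C)(C)C(C)(C)C)ccc1O[Si](C(C)C)(C(C)C)C(C)C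
F4 | step 22 | pentasilyl ether of the target | COc1cc(C(=O)[C@H](CO[Si](C)(C)C(C)(C)C)c2cc([C@H]3OC[C@H]4[C@@H]3CO[C@@H]4c3cc(OC)c4c(c3)[C@@H](CO[Si](C)(C)C(C)(C)C)[C@@H](c3ccc(O[Si](C(C)C)(C(C)C)C(C)C)c(OC)c3)O4)cc(OC)c2O[Si](C)(C)C(C)(C)C)ccc1O[Si](C(C)C)(C(C)C)C(C)C
F5 | step 6 | (1R,2S)-3-(TBS-oxy)-2-(2-hydroxy-3-methoxyphenyl)-1-[3-methoxy-4-(TIPS-oxy)phenyl]propan-1-ol | COc1cc([C@H](O)[C@H](CO[Si](C)(C)C(C)(C)C)c2cccc(OC)c2O)ccc1O[Si](C(C)C)(C(C)C)C(C)C
F6 | step 6 | (1R,2S)-2-(5-bromo-2-hydroxy-3-methoxyphenyl)-3-(TBS-oxy)-1-[3-methoxy-4-(TIPS-oxy)phenyl]propan-1-ol | COc1cc([C@H](O)[C@H](CO[Si](C)(C)C(C)(C)C)c2cc(Br)cc(OC)c2O)ccc1O[Si](C(C)C)(C(C)C)C(C)C
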